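## Retrosynthetic overview

1. Target 10 ⇐ one-pot methanolysis of the all-cis tetrahydropyranyl trifluoroacetate 9, which removes the trifluoroacetate, two aryl acetates and one aryl TBS ether.
2. The tetrahydropyran is the only ring formed (both arenes are bought) ⇐ TFA Prins cyclisation of (S)-homoallylic alcohol 6 with aryl aldehyde 8, forming O1–C2, C2–C3 and C4–O.
3. 6 ⇐ Keck asymmetric allylation of 3-arylpropanal 4, the only absolute stereocontrol step; 4 ⇐ ethyl dihydroferulate 1 by TBS protection and DIBAL-H.
4. 8 ⇐ 5-hydroxyvanillin 7 by diacetylation.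

Assumption: 1, 7 and all reagents written over the arrows are catalogue chemicals; only substrates, intermediates and products are numbered, reagents are not.

## Route

Step 1
Reactants: 1 ethyl 3-(4-hydroxy-3-methoxyphenyl)propanoate
Product: 2 ethyl 3-[4-(tert-butyldimethylsilyloxy)-3-methoxyphenyl]propanoate
Conditions: TBSCl (1.2 equiv), imidazole (2.5 equiv), DMF, rt
Reagents that add atoms: tert-butyldimethylsilyl chloride, CC(C)(C)[Si](C)(C)Cl
Why: Imidazole-promoted silylation (Corey TBS protection) of the only free OH, the phenol, leaves the ester untouched and forms no stereocentre.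

Step 2
Reactants: 2 ethyl 3-[4-(tert-butyldimethylsilyloxy)-3-methoxyphenyl]propanoate
Product: 4 3-[4-(tert-butyldimethylsilyloxy)-3-methoxyphenyl]propanal, via aluminium hemiacetal 3 (not isolated)
Conditions: DIBAL-H (1.1 equiv), CH2Cl2, −78 °C; MeOH quench, aq. Rochelle salt
Reagents that add atoms: none
Why: DIBAL-H half-reduction of an ester stops at the tetrahedral aluminium hemiacetal 3, which is stable at −78 °C and collapses to the aldehyde only on aqueous work-up, while the aryl silyl ether is inert; no stereocentre is formed.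

Step 3
Reactants: 4 3-[4-(tert-butyldimethylsilyloxy)-3-methoxyphenyl]propanal
Product: 6 (S)-1-[4-(tert-butyldimethylsilyloxy)-3-methoxyphenyl]hex-5-en-3-ol, via tributylstannyl ether 5 (not isolated)
Conditions: (R)-BINOL (20 mol%), Ti(OiPr)4 (10 mol%), 4 Å MS, CH2Cl2; allylSnBu3 (1.5 equiv), −78 → −20 °C, 72 h; sat. aq. NaHCO3
Reagents that add atoms: allyltributylstannane, C=CC[Sn](CCCC)(CCCC)CCCC
Why: In the Keck asymmetric allylation the (R)-BINOL–Ti(IV) Lewis acid directs allyl transfer to the Re face of the unbranched aliphatic aldehyde, giving the (S)-carbinol (S because allyl outranks the arylethyl chain) as its stannyl ether 5, which is hydrolysed on work-up.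

Step 4
Reactants: 7 3,4-dihydroxy-5-methoxybenzaldehyde (5-hydroxyvanillin)
Product: 8 3,4-diacetoxy-5-methoxybenzaldehyde
Conditions: Ac2O (2.5 equiv), pyridine, DMAP (cat.), CH2Cl2, 0 °C → rt
Reagents that add atoms: acetic anhydride, CC(=O)OC(C)=O
Why: DMAP-catalysed acylation caps both phenols as electron-withdrawing acetates, which keep the aldehyde electrophilic for the Prins step and come off in the final methanolysis; no stereocentre is formed.

Step 5
Reactants: 6 (S)-1-[4-(tert-butyldimethylsilyloxy)-3-methoxyphenyl]hex-5-en-3-ol; 8 3,4-diacetoxy-5-methoxybenzaldehyde (1.5 equiv)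
Product: 10 (2S,4R,6S)-2-(3,4-dihydroxy-5-methoxyphenyl)-6-[2-(4-hydroxy-3-methoxyphenyl)ethyl]tetrahydro-2H-pyran-4-ol (target CNP0399218.1), via tetrahydropyranyl trifluoroacetate 9 (not isolated)
Conditions: TFA (15 equiv), CH2Cl2, 0 °C → rt, 4 h; aq. NaHCO3 wash, concentrate; then K2CO3 (0.5 equiv, catalytic base), degassed MeOH, rt, under Ar
Reagents that add atoms: trifluoroacetic acid, OC(=O)C(F)(F)F
Why: In this Prins cyclisation the (E)-oxocarbenium ion from 6 and 8 closes through a chair transition state with aryl and arylethyl groups equatorial (2,6-cis, C2 set relative to the untouched (S)-carbinol carbon), the C4 cation is trapped equatorially by trifluoroacetate (all-cis, C4 R), and base-catalysed methanolysis then cleaves the trifluoroacetate, both aryl acetates and the aryl TBS ether in the same operation.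

## Compound list

1 | ethyl 3-(4-hydroxy-3-methoxyphenyl)propanoate (ethyl dihydroferulate) | CCOC(=O)CCc1ccc(O)c(OC)c1 | starting material
2 | ethyl 3-[4-(tert-butyldimethylsilyloxy)-3-methoxyphenyl]propanoate | CCOC(=O)CCc1ccc(O[Si](C)(C)C(C)(C)C)c(OC)c1 | intermediate
3 | diisobutylaluminium alkoxide of the ethyl hemiacetal of aldehyde 4 (tetrahedral DIBAL adduct, hemiacetal carbon not controlled) | CCOC(CCc1ccc(O[Si](C)(C)C(C)(C)C)c(OC)c1)O[Al](CC(C)C)CC(C)C | intermediate (not isolated)
4 | 3-[4-(tert-butyldimethylsilyloxy)-3-methoxyphenyl]propanal | O=CCCc1ccc(O[Si](C)(C)C(C)(C)C)c(OC)c1 | intermediate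
5 | tributylstannyl ether of (S)-1-[4-(tert-butyldimethylsilyloxy)-3-methoxyphenyl]hex-5-en-3-ol | COc1cc(CC[C@H](O[Sn](CCCC)(CCCC)CCCC)CC=C)ccc1O[Si](C)(C)C(C)(C)C | intermediate (not isolated)
6 | (S)-1-[4-(tert-butyldimethylsilyloxy)-3-methoxyphenyl]hex-5-en-3-ol | COc1cc(CC[C@H](O)CC=C)ccc1O[Si](C)(C)C(C)(C)C | intermediate
7 | 3,4-dihydroxy-5-methoxybenzaldehyde (5-hydroxyvanillin) | COc1cc(C=O)cc(O)c1O | starting material
8 | 3,4-diacetoxy-5-methoxybenzaldehyde | COc1cc(C=O)cc(OC(C)=O)c1OC(C)=O | intermediate
9 | (2S,4R,6S)-2-(3,4-diacetoxy-5-methoxyphenyl)-6-{2-[4-(tert-butyldimethylsilyloxy)-3-methoxyphenyl]ethyl}tetrahydro-2H-pyran-4-yl trifluoroacetate (all-cis) | COc1cc(CC[C@H]2C[C@@H](OC(=O)C(F)(F)F)C[C@@H](c3cc(OC(C)=O)c(OC(C)=O)c(OC)c3)O2)ccc1O[Si](C)(C)C(C)(C)C | intermediate (not isolated)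
10 | (2S,4R,6S)-2-(3,4-dihydroxy-5-methoxyphenyl)-6-[2-(4-hydroxy-3-methoxyphenyl)ethyl]tetrahydro-2H-pyran-4-ol (all-cis) | COc1cc(CC[C@H]2C[C@@H](O)C[C@@H](c3cc(O)c(O)c(OC)c3)O2)ccc1O | target

## Step count and risk

Total step count: 5. Longest linear sequence: 4 (steps 1, 2, 3, 5; step 4 is the one-step side branch).

The three steps most likely to fail:

Step 5 (Prins cyclisation and global methanolysis). The aryl-conjugated oxocarbenium ion may cyclise slowly, aldehyde exchange through 2-oxonia-Cope rearrangement may give symmetric tetrahydropyrans, and the free catechol is air-sensitive in base. The fallback reverses the roles of the two partners and sets out from aldehyde 8. A Keck allylation with (S)-BINOL/Ti(OiPr)4 and allyltributylstannane (CH2Cl2, −20 °C) gives, through the tributylstannyl ether of the product F1, the benzylic homoallylic alcohol (S)-1-(3,4-diacetoxy-5-methoxyphenyl)but-3-en-1-ol F2. Attack is on the Si face, and the descriptor is S because aryl outranks allyl. F2 is then condensed with the aliphatic aldehyde 4 from step 2 under TFA/CH2Cl2. The oxocarbenium ion is now non-conjugated and more reactive, and the electron-poor diacetoxyaryl group disfavours benzylic ionisation that would erode the ee. The same all-cis chair cyclisation brings the fallback back to the route at trifluoroacetate 9, which is methanolysed to 10 as in step 5.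

Step 3 (Keck allylation). The reaction is slow, the ee depends on catalyst preparation, and tin residues must be removed. The fallback changes the oxidation level of the substrate and sets out from ester 2. Full reduction with LiAlH4 (THF, 0 °C) gives 3-[4-(tert-butyldimethylsilyloxy)-3-methoxyphenyl]propan-1-ol F3. F3 is then allylated directly by Krische iridium-catalysed transfer-hydrogenative coupling with allyl acetate ([Ir(cod)Cl]2, (R)-BINAP, 4-chloro-3-nitrobenzoic acid, Cs2CO3 20 mol%, THF, 100 °C), in which the aldehyde is only generated transiently on the metal. The (R)-ligand is expected to give the (S)-alcohol, but I am less sure of this sense than of the Keck one, so it should be checked by Mosher ester analysis and the antipodal ligand used if needed. This fallback comes back to the route at homoallylic alcohol 6.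

Step 2 (DIBAL-H half-reduction). Over-reduction to the primary alcohol or incomplete conversion is possible. The fallback sets out from ester 2, which is converted with MeNH(OMe)·HCl and iPrMgCl (THF, −20 → 0 °C) into the Weinreb amide N-methoxy-N-methyl-3-[4-(tert-butyldimethylsilyloxy)-3-methoxyphenyl]propanamide F4. Reduction of F4 with LiAlH4 (THF, −78 → 0 °C) cannot proceed past the aldehyde oxidation level before work-up, and the fallback comes back to the route at aldehyde 4.

Further compounds
F1 | step 5 | tributylstannyl ether of (S)-1-(3,4-diacetoxy-5-methoxyphenyl)but-3-en-1-ol | C=CC[C@H](O[Sn](CCCC)(CCCC)CCCC)c1cc(OC(C)=O)c(OC(C)=O)c(OC)c1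
F2 | step 5 | (S)-1-(3,4-diacetoxy-5-methoxyphenyl)but-3-en-1-ol | C=CC[C@H](O)c1cc(OC(C)=O)c(OC(C)=O)c(OC)c1
F3 | step 3 | 3-[4-(tert-butyldimethylsilyloxy)-3-methoxyphenyl]propan-1-ol | OCCCc1ccc(O[Si](C)(C)C(C)(C)C)c(OC)c1
F4 | step 2 | N-methoxy-N-methyl-3-[4-(tert-butyldimethylsilyloxy)-3-methoxyphenyl]propanamide | CON(C)C(=O)CCc1ccc(O[Si](C)(C)C(C)(C)C)c(OC)c1
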